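(Readings and results were computed for an exercise; scatter was added.)

Amounts here are chances, so I follow one molecule of starting material through two forks. At the first it leaves the balance or survives; at the second a survivor becomes side product or joins the pair of target and isomer of the product.

all flasks: starting material 0.10 M

| run | protic impurity | remark | time |
|---|---|---|---|
| oak | 0.013 M | run made earlier |  |
| birch | 0.032 M | run made earlier |  |
| Monday's | 0.0100 M |  | 30 h |
| Thursday's | 0.0200 M |  | 30 h |

| run | time / h | starting material / % | side product / % | target / % | isomer of the product / % |
|---|---|---|---|---|---|
| oak | 2.50 | 13.9 | 39.8 | 28.4 | 7.2 |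
| oak | 8.00 | 0.6 | 46.5 | 21.3 | 19.2 |
| oak | 15.0 | 0.2 | 46.6 | 18.2 | 22.4 |
| oak | 20.0 | 0.4 | 46.1 | 17.7 | 23.8 |
| birch | 1.50 | 23.0 | 28.2 | 21.7 | 2.9 |
| birch | 4.00 | 2.7 | 37.2 | 21.9 | 10.8 |
| birch | 10.0 | 0.2 | 37.8 | 16.2 | 17.4 |
| birch | 20.0 | 0.1 | 38.7 | 15.0 | 19.3 |

(readings scatter by 0.3 percentage points)

- which of these there is most of at the end, counted by the starting material in it, Monday's (target / isomer of the product / side product / starting material)
- which of these there is most of at the end, counted by the starting material in it, Thursday's (target / isomer of the product / side product / starting material)
- final amount of the leader among these, as a percentage of the starting material charged, in Monday's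
- final amount of the leader among these, as a percentage of the starting material charged, in Thursday's

With starting material at 0.10 M in oak, birch, Monday's and Thursday's, the charges of these flasks fold into one number, the equivalents ε, protic impurity over starting material: 13.0% in oak, 32.0% in birch. Oak's side product reads 46.5% at 8.00 h and 46.1% at 20.0 h, so I take the last readings as the end. There oak is short of 12.0% and birch of 26.9%. Of the survivors, side product holds the share f, the selectivity, which reads 52.8%. That is more than the 47.2% that target and isomer share, so side product leads in Monday's and Thursday's.

Is ε enough, taking each equivalent to remove one molecule? Birch would then hold 35.9% of side product, less than its reading of 38.7%. It is not: the loss per equivalent reads 0.923 in oak and 0.841 in birch. I draw that as a straight line in ε, interpolated for Thursday's at 20.0% but extrapolated below oak for Monday's at 10.0%, and reckon losses of 9.36% for Monday's and 17.9% for Thursday's, hence 47.9% and 43.3% of side product.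

The forecast names side product for Monday's and side product for Thursday's, at 47.6% and 43.3%, the first a little below mine and the second level with it, on the grounds of a loss near one starting material per impurity, “tapering slightly at higher loading”.

The flask gives side product for Monday's at 48.1% and side product for Thursday's at 43.5%.

    target ⇌ isomer of the product (K = 1.32, k = 0.00271 min⁻¹)
    starting material + protic impurity → quenched substrate (k = 0.321 M⁻¹ min⁻¹)
    starting material → target (k = 0.00553 min⁻¹)
    starting material → side product (k = 0.00623 min⁻¹)

Monday's holds 9.16% as quenched substrate at 30.0 h, so its survivors are 53.0% side product, beside f at 52.8%. A neighbour like Thursday's but with 0.40 M of starting material has ε of 5.00%. The same line, extrapolated below oak, gives a loss of 4.79%, so f predicts 50.3% of side product, and that flask ends at 50.3%.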